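The route rests on disconnecting the bond between ring carbon C8 and side-chain methylene C7 (prostanoic acid numbering, C1 = CO2H). The key step exploits the vicinal trans side chains on cyclopentane carbons C12 and C8 next to oxygenated C9: with C9 as a ketone, C12 is the electrophilic beta carbon of an enone and C8 the nucleophilic alpha carbon. In one flask an (S,E)-alkenyl zincate adds to (R)-4-silyloxycyclopent-2-enone (C12–C13) and the resulting enolate is alkylated by a C1–C7 propargylic iodide (C7–C8). The precursors are thus three simple fragments; the C11 stereocenter controls C12 and, through it, C8. Ketone reduction, alkyne saturation and deprotection follow.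

Key step: step 6

Remark: prostanoic acid numbering is used throughout (C8–C12 = ring, C13–C20 = lower chain); TBS = tert-butyldimethylsilyl; (S)-oct-1-yn-3-ol, hex-5-ynoic acid and (R)-4-(tert-butyldimethylsilyloxy)cyclopent-2-en-1-one are taken as catalogue chemicals.

Step 1
Reactants: 1 (S)-oct-1-yn-3-ol
Product: 2 (S)-tert-butyldimethyl(oct-1-yn-3-yloxy)silane
Conditions: TBSCl, imidazole, DMF, 0 °C → rt
Reagents that add atoms: tert-butyldimethylsilyl chloride, CC(C)(C)[Si](C)(C)Cl
Why: Imidazole-promoted silylation of the secondary propargylic alcohol (standard TBS ether formation) does not touch the stereocenter that later becomes C15.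

Step 2
Reactants: 2 (S)-tert-butyldimethyl(oct-1-yn-3-yloxy)silane
Product: 4 tert-butyl{[(1E,3S)-1-iodooct-1-en-3-yl]oxy}dimethylsilane, via alkenylzirconocene chloride 3 (not isolated)
Conditions: Cp2Zr(H)Cl, THF, rt; then I2, 0 °C
Reagents that add atoms: iodine, II
Why: Hydrozirconation adds Zr–H syn across the terminal alkyne with zirconium on the terminal carbon, and iodinolysis of the C–Zr bond goes with retention, so the (E)-iodide should form as one regio- and stereoisomer (hydrozirconation–iodination).

Step 3
Reactants: 5 hex-5-ynoic acid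
Product: 7 7-hydroxyhept-5-ynoic acid, via dilithium alkynide carboxylate 6 (not isolated)
Conditions: n-BuLi (2.1 equiv), THF/DMPU, −78 → 0 °C; (CH2O)n, 0 °C → rt; aq. HCl
Reagents that add atoms: paraformaldehyde (as formaldehyde), C=O
Why: The second equivalent of n-BuLi deprotonates the alkyne C–H of the lithium carboxylate, and the acetylide carbon adds to formaldehyde (acetylide hydroxymethylation), the carboxylate being inert toward its own acetylide.

Step 4
Reactants: 7 7-hydroxyhept-5-ynoic acid
Product: 8 methyl 7-hydroxyhept-5-ynoate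
Conditions: MeOH, cat. H2SO4, rt
Reagents that add atoms: methanol, CO
Why: Fischer esterification in a large excess of methanol should convert the acid into the methyl ester without affecting the propargylic alcohol.

Step 5
Reactants: 8 methyl 7-hydroxyhept-5-ynoate
Product: 9 methyl 7-iodohept-5-ynoate
Conditions: PPh3, I2, imidazole, CH2Cl2, 0 °C, dark
Reagents that add atoms: iodine, II
Why: Appel-type iodination, in which the primary propargylic alcohol is activated as an oxyphosphonium ion and displaced by iodide in an SN2 reaction.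

Step 6
Reactants: 4 tert-butyl{[(1E,3S)-1-iodooct-1-en-3-yl]oxy}dimethylsilane; 10 (R)-4-(tert-butyldimethylsilyloxy)cyclopent-2-en-1-one; 9 methyl 7-iodohept-5-ynoate
Product: 14 methyl 7-[(1R,2R,3R)-3-(tert-butyldimethylsilyloxy)-2-[(1E,3S)-3-(tert-butyldimethylsilyloxy)oct-1-enyl]-5-oxocyclopentyl]hept-5-ynoate, via alkenyllithium 11 (not isolated), via lithium alkenyldimethylzincate 12 (not isolated), via zinc enolate 13 (not isolated)
Conditions: 4, t-BuLi (2.0 equiv), Et2O, −78 °C; Me2Zn (1.0 equiv), THF, 0 °C; 10, −78 °C; HMPA, 9 (excess), −78 → −40 °C; aq. NH4Cl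
Reagents that add atoms: none
Why: Iodine–lithium exchange gives alkenyllithium 11, which forms the mixed zincate 12 with Me2Zn; 12 transfers only its alkenyl group in a 1,4-addition to enone 10, and the regiodefined enolate 13 (C8=C9, oxygen on zinc) is C-alkylated in an HMPA-promoted SN2 reaction at the propargylic CH2–I of 9, which creates the C7–C8 bond. The closest known reaction type is the tandem conjugate addition–enolate alkylation (three-component coupling) of 4-silyloxycyclopent-2-enones with alkenyl zincates and propargylic or allylic iodides. No ring is closed; the cyclopentane comes intact from 10. C12 is set by the C11 silyloxy group, which blocks its own face so that the alkenyl group enters trans to it, and C8 is set by the new C12 substituent, the electrophile approaching the enolate anti to it (8,12-trans, which is also the thermodynamic arrangement). The step needs alkylation to outrun enolate proton exchange and beta-elimination of the C11 silyloxide, and it needs C- over O-alkylation and SN2 over SN2' attack. The low basicity of the zinc-bound enolate, HMPA activation, the excess of the reactive primary propargylic iodide and temperatures at or below −40 °C should secure this, with the methyl groups on zinc acting as non-transferred spectators.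

Step 7
Reactants: 14 methyl 7-[(1R,2R,3R)-3-(tert-butyldimethylsilyloxy)-2-[(1E,3S)-3-(tert-butyldimethylsilyloxy)oct-1-enyl]-5-oxocyclopentyl]hept-5-ynoate
Product: 15 methyl 7-[(1R,2R,3R,5S)-3-(tert-butyldimethylsilyloxy)-5-hydroxy-2-[(1E,3S)-3-(tert-butyldimethylsilyloxy)oct-1-enyl]cyclopentyl]hept-5-ynoate
Conditions: LiBH(s-Bu)3, THF, −78 °C; aq. NH4Cl
Reagents that add atoms: none
Why: The bulky hydride should attack the C9 carbonyl from the beta face, away from the alpha-oriented C8 side chain and C11 silyloxy group, giving the 9-alpha (9S) alcohol (substrate-controlled diastereoselective ketone reduction), while ester and alkyne are inert at −78 °C.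

Step 8
Reactants: 15 methyl 7-[(1R,2R,3R,5S)-3-(tert-butyldimethylsilyloxy)-5-hydroxy-2-[(1E,3S)-3-(tert-butyldimethylsilyloxy)oct-1-enyl]cyclopentyl]hept-5-ynoate
Product: 17 methyl 7-[(1R,2R,3R,5S)-3-(tert-butyldimethylsilyloxy)-5-hydroxy-2-[(1E,3S)-3-(tert-butyldimethylsilyloxy)oct-1-enyl]cyclopentyl]heptanoate, via cis-alkene 16 (not isolated)
Conditions: H2 (1 atm), 5% Pd/C, EtOAc, −20 → 0 °C, stopped after 2 equiv H2
Reagents that add atoms: none
Why: Heterogeneous hydrogenation should saturate the exposed C5–C6 triple bond through the cis-alkene much faster than the trans C13–C14 olefin, which is screened on both sides by the C11 and C15 silyloxy groups; low temperature and the stop at two equivalents of H2 protect that olefin and the allylic C15–O bond (chemoselective catalytic hydrogenation).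

Step 9
Reactants: 17 methyl 7-[(1R,2R,3R,5S)-3-(tert-butyldimethylsilyloxy)-5-hydroxy-2-[(1E,3S)-3-(tert-butyldimethylsilyloxy)oct-1-enyl]cyclopentyl]heptanoate
Product: 19 prostaglandin F1alpha (7-[(1R,2R,3R,5S)-3,5-dihydroxy-2-[(1E,3S)-3-hydroxyoct-1-enyl]cyclopentyl]heptanoic acid), via lithium carboxylate 18 (not isolated)
Conditions: LiOH, THF/H2O, rt; then AcOH/THF/H2O (3:1:1), rt → 40 °C
Reagents that add atoms: lithium hydroxide, [Li+].[OH-]
Why: Saponification of the methyl ester, followed in the same flask by acid-catalysed hydrolysis of both secondary TBS ethers in aqueous acetic acid, should release the trihydroxy acid; the F-type ring has no beta-hydroxy ketone, so neither stage can cause elimination or epimerisation.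

Compound list
1 | (S)-oct-1-yn-3-ol | CCCCC[C@H](O)C#C | starting material
2 | (S)-tert-butyldimethyl(oct-1-yn-3-yloxy)silane | CCCCC[C@H](O[Si](C)(C)C(C)(C)C)C#C | intermediate
3 | chlorobis(cyclopentadienyl)[(1E,3S)-3-(tert-butyldimethylsilyloxy)oct-1-enyl]zirconium, formed in situ (cyclopentadienyl rings drawn sigma-bonded) | CCCCC[C@H](O[Si](C)(C)C(C)(C)C)/C=C/[Zr](Cl)(C1C=CC=C1)C1C=CC=C1 | intermediate
4 | tert-butyl{[(1E,3S)-1-iodooct-1-en-3-yl]oxy}dimethylsilane | CCCCC[C@H](O[Si](C)(C)C(C)(C)C)/C=C/I | intermediate
5 | hex-5-ynoic acid | C#CCCCC(=O)O | starting material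
6 | dilithium salt of hex-5-ynoic acid (carboxylate and terminal acetylide), formed in situ | [Li+].[Li+].[C-]#CCCCC(=O)[O-] | intermediate
7 | 7-hydroxyhept-5-ynoic acid | OCC#CCCCC(=O)O | intermediate
8 | methyl 7-hydroxyhept-5-ynoate | COC(=O)CCCC#CCO | intermediate
9 | methyl 7-iodohept-5-ynoate | COC(=O)CCCC#CCI | intermediate
10 | (R)-4-(tert-butyldimethylsilyloxy)cyclopent-2-en-1-one | O=C1C[C@@H](O[Si](C)(C)C(C)(C)C)C=C1 | starting material
11 | [(1E,3S)-3-(tert-butyldimethylsilyloxy)oct-1-enyl]lithium, formed in situ | CCCCC[C@H](O[Si](C)(C)C(C)(C)C)/C=C/[Li] | intermediate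
12 | lithium [(1E,3S)-3-(tert-butyldimethylsilyloxy)oct-1-enyl]dimethylzincate, formed in situ | CCCCC[C@H](O[Si](C)(C)C(C)(C)C)/C=C/[Zn-](C)C.[Li+] | intermediate
13 | lithium dimethylzincate enolate (C8=C9, O on zinc) of the 3,4-trans conjugate adduct of 10, formed in situ | CCCCC[C@H](O[Si](C)(C)C(C)(C)C)/C=C/[C@@H]1C=C(O[Zn-](C)C)C[C@H]1O[Si](C)(C)C(C)(C)C.[Li+] | intermediate
14 | methyl 7-[(1R,2R,3R)-3-(tert-butyldimethylsilyloxy)-2-[(1E,3S)-3-(tert-butyldimethylsilyloxy)oct-1-enyl]-5-oxocyclopentyl]hept-5-ynoate (5,6-didehydro-PGE2 methyl ester 11,15-bis-TBS ether) | CCCCC[C@H](O[Si](C)(C)C(C)(C)C)/C=C/[C@@H]1[C@@H](CC#CCCCC(=O)OC)C(=O)C[C@H]1O[Si](C)(C)C(C)(C)C | intermediate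
15 | methyl 7-[(1R,2R,3R,5S)-3-(tert-butyldimethylsilyloxy)-5-hydroxy-2-[(1E,3S)-3-(tert-butyldimethylsilyloxy)oct-1-enyl]cyclopentyl]hept-5-ynoate | CCCCC[C@H](O[Si](C)(C)C(C)(C)C)/C=C/[C@@H]1[C@@H](CC#CCCCC(=O)OC)[C@@H](O)C[C@H]1O[Si](C)(C)C(C)(C)C | intermediate
16 | methyl (5Z)-7-[(1R,2R,3R,5S)-3-(tert-butyldimethylsilyloxy)-5-hydroxy-2-[(1E,3S)-3-(tert-butyldimethylsilyloxy)oct-1-enyl]cyclopentyl]hept-5-enoate, formed in situ | CCCCC[C@H](O[Si](C)(C)C(C)(C)C)/C=C/[C@@H]1[C@@H](C/C=C\CCCC(=O)OC)[C@@H](O)C[C@H]1O[Si](C)(C)C(C)(C)C | intermediate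
17 | methyl 7-[(1R,2R,3R,5S)-3-(tert-butyldimethylsilyloxy)-5-hydroxy-2-[(1E,3S)-3-(tert-butyldimethylsilyloxy)oct-1-enyl]cyclopentyl]heptanoate (PGF1alpha methyl ester 11,15-bis-TBS ether) | CCCCC[C@H](O[Si](C)(C)C(C)(C)C)/C=C/[C@@H]1[C@@H](CCCCCCC(=O)OC)[C@@H](O)C[C@H]1O[Si](C)(C)C(C)(C)C | intermediate
18 | lithium 7-[(1R,2R,3R,5S)-3-(tert-butyldimethylsilyloxy)-5-hydroxy-2-[(1E,3S)-3-(tert-butyldimethylsilyloxy)oct-1-enyl]cyclopentyl]heptanoate, formed in situ | CCCCC[C@H](O[Si](C)(C)C(C)(C)C)/C=C/[C@@H]1[C@@H](CCCCCCC(=O)[O-])[C@@H](O)C[C@H]1O[Si](C)(C)C(C)(C)C.[Li+] | intermediate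
19 | prostaglandin F1alpha, 7-[(1R,2R,3R,5S)-3,5-dihydroxy-2-[(1E,3S)-3-hydroxyoct-1-enyl]cyclopentyl]heptanoic acid | CCCCC[C@H](O)/C=C/[C@@H]1[C@@H](CCCCCCC(=O)O)[C@@H](O)C[C@H]1O | target

Total step count: 9. Longest linear sequence: 7 steps (steps 3, 4, 5, 6, 7, 8 and 9, from hex-5-ynoic acid).

Steps most likely to fail

Step 6. The alkylation may be too slow relative to proton transfer between enolate 13 and already alkylated ketone, which would lead to loss of the C11 silyloxide, to dialkylation or to the simple conjugate adduct. The fallback sets out from 4 and 10 and comes back to the route at 17. The same zincate addition is run, but the enolate is trapped by an aldol addition to commercial methyl 7-oxoheptanoate (O=CCCCCCC(=O)OC) at −78 °C. This is fast and irreversible at that temperature and still forms the C7–C8 bond, and it should give the aldol adduct methyl 7-hydroxy-7-[(1S,2R,3R)-3-(tert-butyldimethylsilyloxy)-2-[(1E,3S)-3-(tert-butyldimethylsilyloxy)oct-1-enyl]-5-oxocyclopentyl]heptanoate F1 as a mixture of C7 epimers. Mesylation and elimination (MsCl, DMAP, CH2Cl2) should give the exocyclic enone 7,8-didehydro-PGE1 methyl ester 11,15-bis-TBS ether F2, mainly 7E, whose geometry is lost in the next operation. Conjugate reduction with Bu3SnH under radical initiation (hydrostannylation to the tin enolate, protonolysis on work-up) should give PGE1 methyl ester 11,15-bis-TBS ether F3 with the trans C8 configuration. Reduction with LiBH(s-Bu)3 as in step 7 then leads to 17; the alkyne-based steps 7 and 8 are not needed on this path.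

Step 8. The palladium surface may discriminate poorly between the C5–C6 unsaturation and the C13–C14 olefin, so that over-reduction or hydrogenolysis of the allylic C15–O bond sets in before the alkyne is consumed. The fallback sets out from 15 and comes back at 17. The reduction is split into two operations that are each selective by themselves. Semi-hydrogenation over Pd/BaSO4 with quinoline gives the cis-alkene 16, now isolated. Homogeneous hydrogenation with RhCl(PPh3)3 (benzene/ethanol, H2 1 atm) then reduces the unhindered cis-disubstituted olefin and should leave the hindered trans olefin untouched. No compound outside the compound list is made (entry F0).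

Step 9. Cleavage of the hindered C11 silyl ether in aqueous acetic acid may be slow, and the long acid stage may allow allylic transposition or epimerisation at C15. The fallback sets out from 17 and comes back at 19. Fluoride-driven desilylation with HF·pyridine in MeCN at 0 °C gives isolated PGF1alpha methyl ester F4. Its ester is then hydrolysed under neutral conditions with porcine liver esterase in pH 7–8 phosphate buffer, so that the free triol never meets acid or strong base.

Further compounds
F1 | step 6 | methyl 7-hydroxy-7-[(1S,2R,3R)-3-(tert-butyldimethylsilyloxy)-2-[(1E,3S)-3-(tert-butyldimethylsilyloxy)oct-1-enyl]-5-oxocyclopentyl]heptanoate (C7 epimers) | CCCCC[C@H](O[Si](C)(C)C(C)(C)C)/C=C/[C@@H]1[C@@H](C(O)CCCCCC(=O)OC)C(=O)C[C@H]1O[Si](C)(C)C(C)(C)C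
F2 | step 6 | methyl (7E)-7-[(2R,3R)-3-(tert-butyldimethylsilyloxy)-2-[(1E,3S)-3-(tert-butyldimethylsilyloxy)oct-1-enyl]-5-oxocyclopentylidene]heptanoate | CCCCC[C@H](O[Si](C)(C)C(C)(C)C)/C=C/[C@@H]1/C(=C\CCCCCC(=O)OC)C(=O)C[C@H]1O[Si](C)(C)C(C)(C)C
F3 | step 6 | methyl 7-[(1R,2R,3R)-3-(tert-butyldimethylsilyloxy)-2-[(1E,3S)-3-(tert-butyldimethylsilyloxy)oct-1-enyl]-5-oxocyclopentyl]heptanoate (PGE1 methyl ester 11,15-bis-TBS ether) | CCCCC[C@H](O[Si](C)(C)C(C)(C)C)/C=C/[C@@H]1[C@@H](CCCCCCC(=O)OC)C(=O)C[C@H]1O[Si](C)(C)C(C)(C)C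
F0 | step 8 | none | none
F4 | step 9 | methyl 7-[(1R,2R,3R,5S)-3,5-dihydroxy-2-[(1E,3S)-3-hydroxyoct-1-enyl]cyclopentyl]heptanoate (PGF1alpha methyl ester) | CCCCC[C@H](O)/C=C/[C@@H]1[C@@H](CCCCCCC(=O)OC)[C@@H](O)C[C@H]1O
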